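**Plan**

- Numbering follows phenanthrene: ring A is C4b–C8a, ring B is C4a/C4b/C8a/C9/C10/C10a, ring C is C1–C4/C4a/C10a, and C2' is the aminal CH. The enabling feature is that rings B and C share the C4a–C10a bond while ring B is completed by C9 (oxygenated, on ring A) and C10 (a bare CH2). That is the imprint of a 2-alkylbenzaldehyde photoenol (C9, C8a, C4b, C4a) that has added to a vinyl ketone (C10=C10a–C1=O).
- Retrosynthesis: with C8–OH benzylated, C9 as a carbinol and C4a–C10a saturated, C4a–C10a and C9–C10 are cut together, giving aldehyde 24. Further cuts are C1–C10a (vinyl Grignard on a Weinreb amide), C2=C3 (thioiminium condensation), C4–CH3 (enolate methylation), the C2' N,O-acetal, the C3–N amide, and C4–C4a (lateral acylation of an orsellinate with diethyl oxalate).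
- Forward: ring A is bought as methyl orsellinate. The pyrrolidine and oxazolidinone rings close together in step 7, the C2–C1–C10a–C10 arm is attached in steps 12 and 13, and rings B and C close together in step 14. Three adjustments finish the synthesis.
- Stereochemistry: asymmetric transfer hydrogenation sets C4 (S) as a secondary carbinol, which fixes C2' (S) during N,O-acetal closure. Enolisation then erases C4, and methylation on the convex face rebuilds it as the quaternary (R) centre under control of C2' (self-regeneration of the stereocentre). The three centres made in step 14 are removed again.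

Key step: step 14

Remark: the target is drawn as its C9-keto, C10-methylene tautomer; this and the 9-naphthol form differ only by a proton shift, so the route aims at this tautomeric system and reports it as drawn. In compounds 14–24 the bicycle is numbered as a pyrrolo[2,1-b][1,3]oxazole (C2 = C4 of the target, C3 = C3, C7a = C2').

**Route**

Step 1
Reactants: 1 methyl 2,4-dihydroxy-6-methylbenzoate; 2 iodomethane
Product: 3 methyl 2-hydroxy-4-methoxy-6-methylbenzoate
Conditions: MeI (1.1 equiv), K2CO3 (1.1 equiv), acetone, rt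
Reagents that add atoms: none
Why: Williamson etherification: the 2-hydroxyl is tied up in a hydrogen bond to the ester carbonyl, so one equivalent of iodomethane should alkylate only the free 4-hydroxyl.

Step 2
Reactants: 3 methyl 2-hydroxy-4-methoxy-6-methylbenzoate
Product: 4 methyl 2-(benzyloxy)-4-methoxy-6-methylbenzoate
Conditions: BnBr, K2CO3, DMF, 60 °C
Reagents that add atoms: benzyl bromide, BrCc1ccccc1
Why: Williamson etherification of the chelated phenol under more forcing conditions; the benzyl ether should withstand the later bases, hydrides, acids and thionation and leaves by hydrogenolysis in step 17.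

Step 3
Reactants: 4 methyl 2-(benzyloxy)-4-methoxy-6-methylbenzoate; 5 diethyl oxalate
Product: 6 ethyl 3-[3-(benzyloxy)-5-methoxy-2-(methoxycarbonyl)phenyl]-2-oxopropanoate (keto/enol mixture)
Conditions: LiN(iPr)2 (1.1 equiv), THF, −78 °C; cannulated into (CO2Et)2 (4 equiv), THF, −78 °C; AcOH quench
Reagents that add atoms: none
Why: Lateral lithiation of the o-toluate and Claisen-type acylation by diethyl oxalate; inverse addition to excess oxalate keeps the more acidic product from quenching unreacted benzylic anion, and the crude keto ester is used at once because its enol can lactonise to an isocoumarin.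

Step 4
Reactants: 6 ethyl 3-[3-(benzyloxy)-5-methoxy-2-(methoxycarbonyl)phenyl]-2-oxopropanoate
Product: 9 (3S)-8-(benzyloxy)-6-methoxy-1-oxo-3,4-dihydro-1H-isochromene-3-carboxylic acid, via hydroxy diester 7 (not isolated), via hydroxy diacid 8 (not isolated)
Conditions: RuCl[(S,S)-TsDPEN](p-cymene) (1 mol%), HCO2H/Et3N 5:2, DMF, rt; then LiOH·H2O, THF/H2O, rt; then 2 M HCl, rt to 40 °C
Reagents that add atoms: lithium hydroxide, [Li+].[OH-]
Why: Noyori asymmetric transfer hydrogenation of the α-keto ester through its keto tautomer sets C4: with the ester carbonyl in the π-directing role the (S,S)-catalyst is expected to give the (S)-carbinol (sense to be confirmed by Mosher ester analysis, the antipodal catalyst being used otherwise), and saponification followed by acidification closes the δ-lactone, which ties the C4 hydroxyl to C9 and can be recrystallised to raise the ee.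

Step 5
Reactants: 9 (3S)-8-(benzyloxy)-6-methoxy-1-oxo-3,4-dihydro-1H-isochromene-3-carboxylic acid; 10 4,4-diethoxybutan-1-amine
Product: 11 (3S)-8-(benzyloxy)-N-(4,4-diethoxybutyl)-6-methoxy-1-oxo-3,4-dihydro-1H-isochromene-3-carboxamide
Conditions: 1,1'-carbonyldiimidazole, THF, rt; then 10, rt
Reagents that add atoms: none
Why: Amide coupling through the acyl imidazolide, which is far more electrophilic than the electron-rich aryl lactone, under conditions too weakly basic to epimerise C4.

Step 6
Reactants: 11 (3S)-8-(benzyloxy)-N-(4,4-diethoxybutyl)-6-methoxy-1-oxo-3,4-dihydro-1H-isochromene-3-carboxamide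
Product: 12 (2S)-3-[3-(benzyloxy)-2-(hydroxymethyl)-5-methoxyphenyl]-N-(4,4-diethoxybutyl)-2-hydroxypropanamide
Conditions: LiBH4, THF/MeOH, 0 to 40 °C
Reagents that add atoms: none
Why: Chemoselective hydride reduction: LiBH4 reduces lactones but not secondary amides, acetals or benzyl ethers, which frees the C4 hydroxyl and brings C9 to the alcohol level.

Step 7
Reactants: 12 (2S)-3-[3-(benzyloxy)-2-(hydroxymethyl)-5-methoxyphenyl]-N-(4,4-diethoxybutyl)-2-hydroxypropanamide
Product: 14 (2S,7aS)-2-[3-(benzyloxy)-2-(hydroxymethyl)-5-methoxybenzyl]tetrahydropyrrolo[2,1-b][1,3]oxazol-3(2H)-one, via carbinolamide 13 (not isolated)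
Conditions: pyridinium p-toluenesulfonate (0.2 equiv), THF/H2O 4:1, 50 °C; then pyridinium p-toluenesulfonate (0.1 equiv), CH2Cl2, 4 Å molecular sieves, rt
Reagents that add atoms: none
Why: N-acyliminium N,O-acetalisation: hydrolysis of the acetal lets the amide nitrogen close onto the aldehyde, and ionisation of carbinolamide 13 followed by capture by the C4 hydroxyl forms the five-membered N,O-acetal, the new C7a centre being set under reversible conditions by the C2 benzyl arm, which takes the convex face cis to H-7a; the acid is weak enough to spare the acid-labile 2,4-dialkoxybenzyl alcohol.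

Step 8
Reactants: 14 (2S,7aS)-2-[3-(benzyloxy)-2-(hydroxymethyl)-5-methoxybenzyl]tetrahydropyrrolo[2,1-b][1,3]oxazol-3(2H)-one
Product: 15 2-(benzyloxy)-4-methoxy-6-{[(2S,7aS)-3-oxohexahydropyrrolo[2,1-b][1,3]oxazol-2-yl]methyl}benzaldehyde
Conditions: activated MnO2, CH2Cl2, rt
Reagents that add atoms: none
Why: MnO2 oxidation of the electron-rich benzylic alcohol to the aldehyde without touching the lactam or the N,O-acetal.

Step 9
Reactants: 15 2-(benzyloxy)-4-methoxy-6-{[(2S,7aS)-3-oxohexahydropyrrolo[2,1-b][1,3]oxazol-2-yl]methyl}benzaldehyde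
Product: 16 (2S,7aS)-2-[3-(benzyloxy)-2-(dimethoxymethyl)-5-methoxybenzyl]tetrahydropyrrolo[2,1-b][1,3]oxazol-3(2H)-one
Conditions: HC(OMe)3, MeOH, pyridinium p-toluenesulfonate (5 mol%), rt; Et3N quench
Reagents that add atoms: trimethyl orthoformate, COC(OC)OC; methanol, CO
Why: Acid-catalysed acetalisation with orthoformate as water scavenger masks the aldehyde against the enolate, thionation and organometallic steps, under acid too weak to ionise the N-acyl N,O-acetal.

Step 10
Reactants: 16 (2S,7aS)-2-[3-(benzyloxy)-2-(dimethoxymethyl)-5-methoxybenzyl]tetrahydropyrrolo[2,1-b][1,3]oxazol-3(2H)-one; 2 iodomethane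
Product: 17 (2R,7aS)-2-[3-(benzyloxy)-2-(dimethoxymethyl)-5-methoxybenzyl]-2-methyltetrahydropyrrolo[2,1-b][1,3]oxazol-3(2H)-one
Conditions: LiN(iPr)2, THF, −78 °C; MeI, −78 to −40 °C
Reagents that add atoms: none
Why: Diastereoselective enolate alkylation with self-regeneration of the stereocentre: deprotonation flattens C2, and iodomethane should attack the convex face of the cis-fused bicycle, cis to H-7a and away from the pyrrolidine ring, so that C7a alone dictates the quaternary (2R) centre (C4 of the target, methyl cis to H-2').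

Step 11
Reactants: 17 (2R,7aS)-2-[3-(benzyloxy)-2-(dimethoxymethyl)-5-methoxybenzyl]-2-methyltetrahydropyrrolo[2,1-b][1,3]oxazol-3(2H)-one
Product: 18 (2R,7aS)-2-[3-(benzyloxy)-2-(dimethoxymethyl)-5-methoxybenzyl]-2-methyltetrahydropyrrolo[2,1-b][1,3]oxazole-3(2H)-thione
Conditions: Lawesson's reagent (0.6 equiv), pyridine (0.2 equiv), PhMe, 90 °C
Reagents that add atoms: Lawesson's reagent, COc1ccc(cc1)P1(=S)SP(=S)(S1)c1ccc(OC)cc1
Why: Thionation of the only carbonyl group, the lactam, with Lawesson's reagent; pyridine buffers traces of acid that could harm the acetal.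

Step 12
Reactants: 18 (2R,7aS)-2-[3-(benzyloxy)-2-(dimethoxymethyl)-5-methoxybenzyl]-2-methyltetrahydropyrrolo[2,1-b][1,3]oxazole-3(2H)-thione; 2 iodomethane; 19 N,2-dimethoxy-N-methylacetamide
Product: 21 (2Z)-2-[(2R,7aS)-2-[3-(benzyloxy)-2-(dimethoxymethyl)-5-methoxybenzyl]-2-methyltetrahydropyrrolo[2,1-b][1,3]oxazol-3(2H)-ylidene]-N,2-dimethoxy-N-methylacetamide, via thioiminium iodide 20 (not isolated)
Conditions: MeI (5 equiv), MeCN, rt, then evaporation; 19, LiN(SiMe3)2, THF, −78 °C, then the salt, −78 to 0 °C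
Reagents that add atoms: none
Why: S-Methylation gives thioiminium salt 20, and the lithium enolate of 19 adds to its iminium carbon and expels methanethiolate (the thioiminium condensation used to turn lactams into vinylogous amides); 19 can enolise only at the methoxy-bearing CH2, the quaternary C2 cannot epimerise, and the C2=C3 geometry is of no consequence because the push–pull bond rotates easily.

Step 13
Reactants: 21 (2Z)-2-[(2R,7aS)-2-[3-(benzyloxy)-2-(dimethoxymethyl)-5-methoxybenzyl]-2-methyltetrahydropyrrolo[2,1-b][1,3]oxazol-3(2H)-ylidene]-N,2-dimethoxy-N-methylacetamide; 22 vinylmagnesium bromide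
Product: 24 2-(benzyloxy)-4-methoxy-6-{[(2R,3Z,7aS)-3-(1-methoxy-2-oxobut-3-en-1-ylidene)-2-methylhexahydropyrrolo[2,1-b][1,3]oxazol-2-yl]methyl}benzaldehyde, via ketone acetal 23 (not isolated)
Conditions: CH2=CHMgBr (3 equiv), THF, −40 to 0 °C; then poured into 1 M HCl/THF, 0 °C
Reagents that add atoms: water, O
Why: Weinreb ketone synthesis: the magnesium chelate stops addition at the ketone stage, and the cold acid quench protonates the liberated N,O-dimethylhydroxylamine (no aza-Michael addition to the vinyl ketone) and hydrolyses the very labile electron-rich aryl dimethyl acetal to the aldehyde.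

Step 14
Reactants: 24 2-(benzyloxy)-4-methoxy-6-{[(2R,3Z,7aS)-3-(1-methoxy-2-oxobut-3-en-1-ylidene)-2-methylhexahydropyrrolo[2,1-b][1,3]oxazol-2-yl]methyl}benzaldehyde
Product: 26 pentacyclic C9 carbinol (8-O-benzyl-4a,9,10,10a-tetrahydro form of the target skeleton; C4 R, C2' S; H-4a and H-10a cis, 9-OH cis to the C4a–C4 bond), via E-dienol 25 (not isolated)
Conditions: hν (365 nm LED), Ti(OiPr)4 (2 equiv), degassed PhMe (2 mM), rt
Reagents that add atoms: none
Why: The excited C9 aldehyde abstracts a hydrogen atom from the benzylic C4a methylene (1,5-hydrogen transfer), and the long-lived E-dienol 25 (C9=C8a–C4b=C4a, with OH and C4 both outward, held by Ti(OiPr)4 as a titanium dienolate) adds suprafacially to the tethered vinyl ketone C10=C10a. The closest known reaction is the intramolecular photoenolization/Diels–Alder reaction of 2-alkylbenzaldehydes carrying an enone on the benzylic arm, a type 1 intramolecular Diels–Alder reaction of a hydroxy-o-quinodimethane. Ring B closes as the (4+2) ring through the new bonds C4a–C10a and C9–C10, and ring C closes in the same event as the six-membered ring spanned by the four-atom tether C4–C3–C2–C1 in the fused mode. C4a and C10a should become cis through the transition state with the C1 carbonyl endo, the C9 hydroxyl ends up cis to C4 because both are outward on the dienol, and the diene face anti to the C4 methyl group is expected to be taken; all three centres are erased in steps 15 and 16, so any mixture converges. The selectivity that must hold is the connectivity (C4a to the substituted carbon C10a, against the electronic preference of a 1-hydroxydiene), and the tether secures it because the bridged alternative would be far too strained; the preset C4 and C2' centres are not involved. Competing absorption by the push–pull enaminone is limited by the narrow 365 nm band and high dilution, and the low rotation barrier of the C2=C3 bond lets the acyl arm reach the reactive geometry.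

Step 15
Reactants: 26 pentacyclic C9 carbinol
Product: 27 pentacyclic 1,9-dione (8-O-benzyl-4a,10,10a-trihydro form; C4 R, C2' S, H-4a and H-10a cis)
Conditions: Dess–Martin periodinane, pyridine, CH2Cl2, 0 °C to rt
Reagents that add atoms: none
Why: Dess–Martin oxidation of the secondary benzylic carbinol to the aryl ketone removes the C9 stereocentre; the vinylogous amide nitrogen is not oxidised.

Step 16
Reactants: 27 pentacyclic 1,9-dione
Product: 30 8-O-benzyl ether of the target (C4a=C10a, C10 H2, C9 ketone; C4 R, C2' S), via silyl enol ether 28 (not isolated), via ene-dione 29 (not isolated)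
Conditions: LiN(SiMe3)2, Me3SiCl, THF, −78 °C; then Pd(OAc)2 (1.1 equiv), MeCN, rt; Et3N (cat.) on work-up
Reagents that add atoms: none
Why: Saegusa–Ito oxidation: kinetic enolisation occurs at C10, the position α to the aryl ketone, Pd(OAc)2 then removes H-10a by β-hydride elimination to give ene-dione 29, and a base-mediated proton shift from C4a to C10 moves the double bond to C4a=C10a, which erases both ring-fusion centres and gives the keto/naphthol tautomer system of the target.

Step 17
Reactants: 30 8-O-benzyl ether of the target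
Product: 31 CNP0528850.1 (target)
Conditions: H2 (1 atm), Pd/C (10%), EtOAc, rt
Reagents that add atoms: none
Why: Hydrogenolysis of the aryl benzyl ether; the tetrasubstituted, conjugated C2=C3 and C4a=C10a double bonds and the aryl ketone should not be reduced at 1 atm in a short reaction.

**Compound list**

1 | methyl 2,4-dihydroxy-6-methylbenzoate (methyl orsellinate) | COC(=O)c1c(C)cc(O)cc1O | starting material
2 | iodomethane | CI | starting material
3 | methyl 2-hydroxy-4-methoxy-6-methylbenzoate | COC(=O)c1c(C)cc(OC)cc1O | intermediate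
4 | methyl 2-(benzyloxy)-4-methoxy-6-methylbenzoate | COC(=O)c1c(C)cc(OC)cc1OCc1ccccc1 | intermediate
5 | diethyl oxalate | CCOC(=O)C(=O)OCC | starting material
6 | ethyl 3-[3-(benzyloxy)-5-methoxy-2-(methoxycarbonyl)phenyl]-2-oxopropanoate | CCOC(=O)C(=O)Cc1cc(OC)cc(OCc2ccccc2)c1C(=O)OC | intermediate
7 | ethyl (2S)-3-[3-(benzyloxy)-5-methoxy-2-(methoxycarbonyl)phenyl]-2-hydroxypropanoate | CCOC(=O)[C@@H](O)Cc1cc(OC)cc(OCc2ccccc2)c1C(=O)OC | intermediate (not isolated)
8 | (2S)-3-[3-(benzyloxy)-2-carboxy-5-methoxyphenyl]-2-hydroxypropanoic acid (dilithium salt in the flask) | OC(=O)[C@@H](O)Cc1cc(OC)cc(OCc2ccccc2)c1C(O)=O | intermediate (not isolated)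
9 | (3S)-8-(benzyloxy)-6-methoxy-1-oxo-3,4-dihydro-1H-isochromene-3-carboxylic acid | OC(=O)[C@@H]1Cc2cc(OC)cc(OCc3ccccc3)c2C(=O)O1 | intermediate
10 | 4,4-diethoxybutan-1-amine | NCCCC(OCC)OCC | starting material
11 | (3S)-8-(benzyloxy)-N-(4,4-diethoxybutyl)-6-methoxy-1-oxo-3,4-dihydro-1H-isochromene-3-carboxamide | CCOC(CCCNC(=O)[C@@H]1Cc2cc(OC)cc(OCc3ccccc3)c2C(=O)O1)OCC | intermediate
12 | (2S)-3-[3-(benzyloxy)-2-(hydroxymethyl)-5-methoxyphenyl]-N-(4,4-diethoxybutyl)-2-hydroxypropanamide | CCOC(CCCNC(=O)[C@@H](O)Cc1cc(OC)cc(OCc2ccccc2)c1CO)OCC | intermediate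
13 | (2S)-3-[3-(benzyloxy)-2-(hydroxymethyl)-5-methoxyphenyl]-2-hydroxy-1-(2-hydroxypyrrolidin-1-yl)propan-1-one (both carbinolamide epimers) | OC1CCCN1C(=O)[C@@H](O)Cc1cc(OC)cc(OCc2ccccc2)c1CO | intermediate (not isolated)
14 | (2S,7aS)-2-[3-(benzyloxy)-2-(hydroxymethyl)-5-methoxybenzyl]tetrahydropyrrolo[2,1-b][1,3]oxazol-3(2H)-one (benzyl arm cis to H-7a) | O=C1N2CCC[C@@H]2O[C@H]1Cc1cc(OC)cc(OCc2ccccc2)c1CO | intermediate
15 | 2-(benzyloxy)-4-methoxy-6-{[(2S,7aS)-3-oxohexahydropyrrolo[2,1-b][1,3]oxazol-2-yl]methyl}benzaldehyde | O=C1N2CCC[C@@H]2O[C@H]1Cc1cc(OC)cc(OCc2ccccc2)c1C=O | intermediate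
16 | (2S,7aS)-2-[3-(benzyloxy)-2-(dimethoxymethyl)-5-methoxybenzyl]tetrahydropyrrolo[2,1-b][1,3]oxazol-3(2H)-one | O=C1N2CCC[C@@H]2O[C@H]1Cc1cc(OC)cc(OCc2ccccc2)c1C(OC)OC | intermediate
17 | (2R,7aS)-2-[3-(benzyloxy)-2-(dimethoxymethyl)-5-methoxybenzyl]-2-methyltetrahydropyrrolo[2,1-b][1,3]oxazol-3(2H)-one (methyl cis to H-7a) | O=C1N2CCC[C@@H]2O[C@]1(C)Cc1cc(OC)cc(OCc2ccccc2)c1C(OC)OC | intermediate
18 | (2R,7aS)-2-[3-(benzyloxy)-2-(dimethoxymethyl)-5-methoxybenzyl]-2-methyltetrahydropyrrolo[2,1-b][1,3]oxazole-3(2H)-thione | S=C1N2CCC[C@@H]2O[C@]1(C)Cc1cc(OC)cc(OCc2ccccc2)c1C(OC)OC | intermediate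
19 | N,2-dimethoxy-N-methylacetamide | COCC(=O)N(C)OC | starting material
20 | (2R,7aS)-2-[3-(benzyloxy)-2-(dimethoxymethyl)-5-methoxybenzyl]-2-methyl-3-(methylsulfanyl)-5,6,7,7a-tetrahydro-2H-pyrrolo[2,1-b][1,3]oxazol-4-ium iodide | CSC1=[N+]2CCC[C@@H]2O[C@]1(C)Cc1cc(OC)cc(OCc2ccccc2)c1C(OC)OC.[I-] | intermediate (not isolated)
21 | (2Z)-2-[(2R,7aS)-2-[3-(benzyloxy)-2-(dimethoxymethyl)-5-methoxybenzyl]-2-methyltetrahydropyrrolo[2,1-b][1,3]oxazol-3(2H)-ylidene]-N,2-dimethoxy-N-methylacetamide | CO/C(C(=O)N(C)OC)=C1\N2CCC[C@@H]2O[C@]1(C)Cc1cc(OC)cc(OCc2ccccc2)c1C(OC)OC | intermediate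
22 | vinylmagnesium bromide | C=C[Mg]Br | starting material
23 | (1Z)-1-[(2R,7aS)-2-[3-(benzyloxy)-2-(dimethoxymethyl)-5-methoxybenzyl]-2-methyltetrahydropyrrolo[2,1-b][1,3]oxazol-3(2H)-ylidene]-1-methoxybut-3-en-2-one | CO/C(C(=O)C=C)=C1\N2CCC[C@@H]2O[C@]1(C)Cc1cc(OC)cc(OCc2ccccc2)c1C(OC)OC | intermediate (not isolated)
24 | 2-(benzyloxy)-4-methoxy-6-{[(2R,3Z,7aS)-3-(1-methoxy-2-oxobut-3-en-1-ylidene)-2-methylhexahydropyrrolo[2,1-b][1,3]oxazol-2-yl]methyl}benzaldehyde | CO/C(C(=O)C=C)=C1\N2CCC[C@@H]2O[C@]1(C)Cc1cc(OC)cc(OCc2ccccc2)c1C=O | intermediate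
25 | E,E-hydroxy-o-quinodimethane (photoenol) of 24: C9(OH)=C8a and C4a=C4b exocyclic, OH and C4 outward | CO/C(C(=O)C=C)=C1\N2CCC[C@@H]2O[C@]1(C)/C=C1\C=C(OC)C=C(OCc2ccccc2)/C1=C\O | intermediate (not isolated)
26 | pentacyclic C9 carbinol, 8-O-benzyl, 4a,9,10,10a-tetrahydro; C4 R, C2' S, cis ring fusion, 9-OH cis to C4 | COC1=C2N3CCC[C@@H]3O[C@]2(C)[C@H]2[C@H](C[C@@H](O)c3c(OCc4ccccc4)cc(OC)cc32)C1=O | intermediate
27 | pentacyclic 1,9-dione, 8-O-benzyl, 4a,10a-dihydro (cis) | COC1=C2N3CCC[C@@H]3O[C@]2(C)[C@H]2[C@H](CC(=O)c3c(OCc4ccccc4)cc(OC)cc32)C1=O | intermediate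
28 | C9 trimethylsilyl enol ether of 27 (C9=C10) | COC1=C2N3CCC[C@@H]3O[C@]2(C)[C@H]2[C@H](C=C(O[Si](C)(C)C)c3c(OCc4ccccc4)cc(OC)cc32)C1=O | intermediate (not isolated)
29 | C10=C10a ene-1,9-dione (H-4a still present) | COC1=C2N3CCC[C@@H]3O[C@]2(C)[C@H]2C(=CC(=O)c3c(OCc4ccccc4)cc(OC)cc32)C1=O | intermediate (not isolated)
30 | 8-O-benzyl ether of the target (keto tautomer drawn) | COC1=C2N3CCC[C@@H]3O[C@]2(C)C2=C(CC(=O)c3c(OCc4ccccc4)cc(OC)cc32)C1=O | intermediate
31 | CNP0528850.1 (C4 R, C2' S) | COC1=C2N3CCC[C@@H]3O[C@]2(C)C2=C(CC(=O)c3c(O)cc(OC)cc32)C1=O | target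

**Count and risks**

Total: 17 steps. Longest linear sequence: 17 steps (1 to 31); the other starting materials enter as bought.

Steps most likely to fail:

1. Step 14. The light may be absorbed or the excited aldehyde quenched by the cross-conjugated enaminone. The excited carbonyl may also abstract a δ-hydrogen from the benzylic OCH2 of the protecting group instead of the C4a hydrogen, and the vinyl ketone may polymerise during a slow reaction. The fallback removes the competing hydrogen donor by changing the protecting group before the vinyl ketone exists. Setting out from 21, hydrogenolysis (H2, Pd/C, EtOAc with a trace of Et3N) would give the phenol F1, and tBuMe2SiCl/imidazole in DMF the silyl ether F2. Vinylmagnesium bromide then gives the ketone acetal F3, which the dilute HCl quench converts to the aldehyde F4. Irradiation as in step 14 passes through the dienol F5 to the carbinol F6. Dess–Martin oxidation gives the dione F7, and the Saegusa–Ito sequence through the silyl enol ether F8 and the ene-dione F9 gives the silyl ether F10. Bu4NF buffered with AcOH (THF, 0 °C) comes back to the route at 31.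

2. Step 12. Addition of the enolate to the neopentyl-like iminium carbon may be slow, so that S-demethylation back to 18 or simple proton transfer takes over. The fallback forms the C2=C3 bond intramolecularly by an Eschenmoser sulfide contraction and adds the oxygen afterwards. Setting out from 18, S-alkylation with 2-bromo-N-methoxy-N-methylacetamide (MeCN, rt) gives the thioiminium bromide F11. PPh3 and Et3N (MeCN, 60 °C) contract it to the vinylogous urea F12. N-Iodosuccinimide (CH2Cl2, 0 °C) gives the C2 iodide F13. An Ullmann-type C–O coupling with methanol (CuI, 3,4,7,8-tetramethyl-1,10-phenanthroline, Cs2CO3, MeOH/PhMe, 80 °C) comes back to the route at 21.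

3. Step 13. The push–pull conjugation may make the Weinreb carbonyl too unreactive towards the Grignard reagent, and vinyl ketone may be lost by conjugate addition during work-up. The fallback goes through the more electrophilic aldehyde. Setting out from 21, iBu2AlH (THF, −78 °C) gives the enal F14, and vinylmagnesium bromide adds to it to give the allylic alcohol F15. MnO2 (CH2Cl2, rt) oxidises this to the ketone acetal, which is where the fallback comes back to the route at 23; the acid treatment of step 13 then gives 24.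

Further compounds
F1 | step 14 | phenol from debenzylation of 21 | CO/C(C(=O)N(C)OC)=C1\N2CCC[C@@H]2O[C@]1(C)Cc1cc(OC)cc(O)c1C(OC)OC
F2 | step 14 | tert-butyldimethylsilyl ether of F1 | CO/C(C(=O)N(C)OC)=C1\N2CCC[C@@H]2O[C@]1(C)Cc1cc(OC)cc(O[Si](C)(C)C(C)(C)C)c1C(OC)OC
F3 | step 14 | silyl-protected vinyl ketone acetal | CO/C(C(=O)C=C)=C1\N2CCC[C@@H]2O[C@]1(C)Cc1cc(OC)cc(O[Si](C)(C)C(C)(C)C)c1C(OC)OC
F4 | step 14 | silyl-protected aldehyde (analogue of 24) | CO/C(C(=O)C=C)=C1\N2CCC[C@@H]2O[C@]1(C)Cc1cc(OC)cc(O[Si](C)(C)C(C)(C)C)c1C=O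
F5 | step 14 | silyl-protected E,E-dienol | CO/C(C(=O)C=C)=C1\N2CCC[C@@H]2O[C@]1(C)/C=C1\C=C(OC)C=C(O[Si](C)(C)C(C)(C)C)/C1=C\O
F6 | step 14 | silyl-protected C9 carbinol (analogue of 26) | COC1=C2N3CCC[C@@H]3O[C@]2(C)[C@H]2[C@H](C[C@@H](O)c3c(O[Si](C)(C)C(C)(C)C)cc(OC)cc32)C1=O
F7 | step 14 | silyl-protected 1,9-dione (analogue of 27) | COC1=C2N3CCC[C@@H]3O[C@]2(C)[C@H]2[C@H](CC(=O)c3c(O[Si](C)(C)C(C)(C)C)cc(OC)cc32)C1=O
F8 | step 14 | C9 trimethylsilyl enol ether of F7 | COC1=C2N3CCC[C@@H]3O[C@]2(C)[C@H]2[C@H](C=C(O[Si](C)(C)C)c3c(O[Si](C)(C)C(C)(C)C)cc(OC)cc32)C1=O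
F9 | step 14 | silyl-protected C10=C10a ene-dione | COC1=C2N3CCC[C@@H]3O[C@]2(C)[C@H]2C(=CC(=O)c3c(O[Si](C)(C)C(C)(C)C)cc(OC)cc32)C1=O
F10 | step 14 | 8-O-tert-butyldimethylsilyl ether of the target | COC1=C2N3CCC[C@@H]3O[C@]2(C)C2=C(CC(=O)c3c(O[Si](C)(C)C(C)(C)C)cc(OC)cc32)C1=O
F11 | step 12 | S-(Weinreb amidomethyl) thioiminium bromide of 18 | CON(C)C(=O)CSC1=[N+]2CCC[C@@H]2O[C@]1(C)Cc1cc(OC)cc(OCc2ccccc2)c1C(OC)OC.[Br-]
F12 | step 12 | vinylogous urea with C2–H (E) | CON(C)C(=O)/C=C1/N2CCC[C@@H]2O[C@]1(C)Cc1cc(OC)cc(OCc2ccccc2)c1C(OC)OC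
F13 | step 12 | C2-iodo vinylogous urea (Z) | CON(C)C(=O)/C(I)=C1/N2CCC[C@@H]2O[C@]1(C)Cc1cc(OC)cc(OCc2ccccc2)c1C(OC)OC
F14 | step 13 | 2-methoxy enal (vinylogous formamide) from 21 | CO/C(C=O)=C1\N2CCC[C@@H]2O[C@]1(C)Cc1cc(OC)cc(OCc2ccccc2)c1C(OC)OC
F15 | step 13 | allylic alcohol from vinyl addition to F14 (both carbinol epimers) | CO/C(C(O)C=C)=C1\N2CCC[C@@H]2O[C@]1(C)Cc1cc(OC)cc(OCc2ccccc2)c1C(OC)OC
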